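**Retrosynthetic overview**

- The target is cut at C2'–C3' (B-alkyl Suzuki coupling, then desilylation) into (S)-6-silyloxy-2-methyl-2-vinyl-2H-chromene and an (E)-alkenyl iodide made from dihydro-β-ionone.
- The plan rests on one feature: C2 of the pyran ring carries CH3 and two carbon arms, ring carbon C3 and side-chain carbon C1'. Both arms can be vinyl groups of an achiral aryl divinylcarbinyl ether, so forming C3=C4 onto an ortho vinyl group picks one of them and creates C2.
- The vinyl chromene therefore comes from an achiral triene by enantiotopic-group-selective ring-closing metathesis with a chiral molybdenum alkylidene.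
- The triene comes from 5-bromo-2-fluorobenzaldehyde and 3-methylpenta-1,4-dien-3-ol by SNAr (C8a–O1 bond), Wittig methylenation, bromide-to-phenol exchange and silylation.
- Ring order: the benzene and cyclohexene rings are bought; the pyran ring is the only ring made (step 6).

Key step: step 6

Assumption: the sense of induction of the chiral molybdenum catalyst on this substrate cannot be predicted with certainty; both antipodes of the diolate are accessible, and the one that gives the (S)-chromene (to be assigned on the first run by chiroptical or crystallographic analysis of a derivative) is used in step 6.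

Handling remark: the tertiary bis-allylic aryl ethers 6, 7, 10 and 11 should be prone to acid-induced ionisation and to aromatic Claisen rearrangement on heating, so they are kept at or below room temperature and purified on base-washed silica. Chromenes 12, 19 and 20 are kept from light.

**Route**

Step 1
Reactants: 1 methyl vinyl ketone; 2 vinylmagnesium bromide
Product: 3 3-methylpenta-1,4-dien-3-ol
Conditions: 2 (1.1 equiv) in THF, 1 added at −78 °C, then 0 °C; sat. aq NH4Cl
Reagents that add atoms: none
Why: Grignard 1,2-addition of the vinyl nucleophile to the ketone carbonyl at low temperature should give the achiral tertiary divinyl carbinol, in which no stereocentre arises.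

Step 2
Reactants: 3 3-methylpenta-1,4-dien-3-ol; 4 5-bromo-2-fluorobenzaldehyde
Product: 6 5-bromo-2-[(3-methylpenta-1,4-dien-3-yl)oxy]benzaldehyde, via sodium 3-methylpenta-1,4-dien-3-olate 5 (not isolated)
Conditions: NaH (1.1 equiv), DMF, 0 °C; then 4, 0 °C to rt; work-up at pH 7 or above
Reagents that add atoms: none
Why: Nucleophilic aromatic substitution (addition–elimination) by the tertiary alkoxide at the C–F carbon activated by the ortho formyl group should displace fluoride and leave the bromide, and the alkoxide has no α-hydrogen to transfer to the aldehyde.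

Step 3
Reactants: 6 5-bromo-2-[(3-methylpenta-1,4-dien-3-yl)oxy]benzaldehyde
Product: 7 4-bromo-2-ethenyl-1-[(3-methylpenta-1,4-dien-3-yl)oxy]benzene
Conditions: Ph3PCH3Br (1.3 equiv), KOtBu (1.25 equiv), THF, 0 °C to rt
Reagents that add atoms: methyltriphenylphosphonium bromide, C[P+](c1ccccc1)(c1ccccc1)c1ccccc1.[Br-]
Why: Wittig methylenation of the non-enolisable aryl aldehyde with the unstabilised ylide should give the styrene under cold basic conditions that the labile ether tolerates.

Step 4
Reactants: 7 4-bromo-2-ethenyl-1-[(3-methylpenta-1,4-dien-3-yl)oxy]benzene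
Product: 10 3-ethenyl-4-[(3-methylpenta-1,4-dien-3-yl)oxy]phenol, via aryllithium 8 (not isolated), via lithium aryltriisopropoxyborate 9 (not isolated)
Conditions: B(OiPr)3 (1.5 equiv) present, n-BuLi (1.15 equiv) added, THF/toluene, −78 °C; then aq NaOH, 30% H2O2, 0 °C; Na2S2O3, neutralise to pH 7
Reagents that add atoms: hydrogen peroxide, OO
Why: Bromine–lithium exchange with in-situ borate capture followed by oxidative C–B to C–O migration (borylation–oxidation) should work because exchange at −78 °C outruns addition of butyllithium to the styrene, the borate present traps the aryllithium at once, the ether carbon has no α-hydrogen for a Wittig rearrangement, and basic peroxide does not epoxidise the isolated alkenes.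

Step 5
Reactants: 10 3-ethenyl-4-[(3-methylpenta-1,4-dien-3-yl)oxy]phenol
Product: 11 tert-butyl{3-ethenyl-4-[(3-methylpenta-1,4-dien-3-yl)oxy]phenoxy}dimethylsilane
Conditions: TBSCl (1.2 equiv), imidazole (2.5 equiv), DMF, 0 °C to rt
Reagents that add atoms: tert-butyldimethylsilyl chloride, CC(C)(C)[Si](C)(C)Cl
Why: Imidazole-promoted silylation of the phenol masks the acidic O–H, which would otherwise protonate the molybdenum alkylidene of the next step.

Step 6
Reactants: 11 tert-butyl{3-ethenyl-4-[(3-methylpenta-1,4-dien-3-yl)oxy]phenoxy}dimethylsilane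
Product: 12 (S)-tert-butyl[(2-ethenyl-2-methyl-2H-chromen-6-yl)oxy]dimethylsilane
Conditions: Mo(=N-2,6-iPr2C6H3)(=CHCMe2Ph)(L) 5 mol%, L = enantiopure 3,3'-di-tert-butyl-5,5',6,6'-tetramethylbiphenyl-2,2'-diolate (antipode as in the assumption), C6H6 (0.05 M), 22 °C, N2 sweep to remove ethylene, dark
Reagents that add atoms: none
Why: The neophylidene should initiate at the unhindered aryl vinyl group to give a molybdenum benzylidene, which undergoes [2+2] cycloaddition with one of the two enantiotopic carbinol vinyl groups; cycloreversion of that metallacyclobutane forms C3=C4, and the methylidene released is turned over with loss of ethylene. The closest known reaction type is the desymmetrising asymmetric ring-closing metathesis of achiral trienyl tertiary ethers by chiral molybdenum imido alkylidene diolates, applied here with an aryl ether and a styrene in the tether. The pyran ring (O1, C2, C3, C4, C4a, C8a) closes by ring-closing metathesis of two terminal alkenes, a six-membered closure favoured by the ortho arrangement of the two arms on the benzene ring and by the fully substituted C2. The C2 stereocentre is set by the axially chiral diolate together with the bulky imido ligand, which make the two possible metallacyclobutanes diastereomeric and unequal in energy. The step needs enantiotopic-group selectivity and ring closure in preference to homocoupling; the carbinol vinyl groups sit on a quaternary carbon and cannot metathesise with each other, so they should neither dimerise nor let the product re-enter the cycle through its spare vinyl group, and removal of ethylene keeps the closure irreversible.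

Step 7
Reactants: 13 dihydro-β-ionone, 4-(2,6,6-trimethylcyclohex-1-en-1-yl)butan-2-one
Product: 15 2-(but-3-yn-1-yl)-1,3,3-trimethylcyclohex-1-ene, via enol diethyl phosphate 14 (not isolated)
Conditions: LDA (1.05 equiv), THF, −78 °C; ClP(O)(OEt)2 (1.1 equiv), −78 °C to rt; then LDA (2.3 equiv), THF, −78 °C to rt; H2O
Reagents that add atoms: none
Why: Kinetic deprotonation on the methyl side, O-phosphorylation of the enolate and LDA-induced β-elimination of diethyl phosphate (methyl ketone to terminal alkyne by enol phosphate elimination) should give the acetylide, which is protonated on quench.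

Step 8
Reactants: 15 2-(but-3-yn-1-yl)-1,3,3-trimethylcyclohex-1-ene
Product: 17 2-[(E)-4-iodo-3-methylbut-3-en-1-yl]-1,3,3-trimethylcyclohex-1-ene, via alkenyldimethylalane 16 (not isolated)
Conditions: AlMe3 (2.5 equiv), Cp2ZrCl2 (0.25 equiv), CH2Cl2, 0 °C to rt; then I2 (1.3 equiv), THF, −30 to 0 °C
Reagents that add atoms: trimethylaluminium, C[Al](C)C; iodine, II
Why: Negishi zirconium-catalysed carboalumination adds methyl and aluminium syn across the terminal alkyne with methyl on the internal carbon, and iodinolysis of the C–Al bond with retention should give the E iodide while the tetrasubstituted ring alkene stays inert.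

Step 9
Reactants: 12 (S)-tert-butyl[(2-ethenyl-2-methyl-2H-chromen-6-yl)oxy]dimethylsilane; 17 2-[(E)-4-iodo-3-methylbut-3-en-1-yl]-1,3,3-trimethylcyclohex-1-ene
Product: 19 tert-butyldimethyl({(S)-2-methyl-2-[(E)-4-methyl-6-(2,6,6-trimethylcyclohex-1-en-1-yl)hex-3-en-1-yl]-2H-chromen-6-yl}oxy)silane, via B-alkyl-9-borabicyclononane 18 (not isolated)
Conditions: 12, 9-BBN (1.4 equiv), THF, 0 °C to rt; then 17 (1.2 equiv), PdCl2(dppf) 5 mol% (dppf = 1,1'-bis(diphenylphosphino)ferrocene), AsPh3 10 mol%, 3 M aq K3PO4, DMF, rt, dark
Reagents that add atoms: none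
Why: Anti-Markovnikov hydroboration with 9-BBN should select the monosubstituted vinyl group over the cis-disubstituted ring alkene C3=C4, and the B-alkyl Suzuki–Miyaura coupling with the alkenyl iodide proceeds with retention of the E geometry at room temperature without touching C2; any partial loss of the aryl silyl ether in the aqueous base is harmless because step 10 removes it.

Step 10
Reactants: 19 tert-butyldimethyl({(S)-2-methyl-2-[(E)-4-methyl-6-(2,6,6-trimethylcyclohex-1-en-1-yl)hex-3-en-1-yl]-2H-chromen-6-yl}oxy)silane
Product: 20 (S)-2-methyl-2-[(E)-4-methyl-6-(2,6,6-trimethylcyclohex-1-en-1-yl)hex-3-en-1-yl]-2H-chromen-6-ol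
Conditions: TBAF (1.1 equiv), THF, 0 °C, argon, dark; aqueous work-up
Reagents that add atoms: none
Why: Fluoride-induced desilylation of the aryl silyl ether, driven by Si–F bond formation, should free the phenol at 0 °C without affecting the alkenes, the allylic aryl ether or the C2 stereocentre.

**Compound list**

1 | methyl vinyl ketone (but-3-en-2-one) | CC(=O)C=C | starting material
2 | vinylmagnesium bromide | C=C[Mg]Br | starting material
3 | 3-methylpenta-1,4-dien-3-ol | C=CC(C)(O)C=C | intermediate
4 | 5-bromo-2-fluorobenzaldehyde | O=Cc1cc(Br)ccc1F | starting material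
5 | sodium 3-methylpenta-1,4-dien-3-olate | [Na+].[O-]C(C)(C=C)C=C | intermediate
6 | 5-bromo-2-[(3-methylpenta-1,4-dien-3-yl)oxy]benzaldehyde | O=Cc1cc(Br)ccc1OC(C)(C=C)C=C | intermediate
7 | 4-bromo-2-ethenyl-1-[(3-methylpenta-1,4-dien-3-yl)oxy]benzene | C=Cc1cc(Br)ccc1OC(C)(C=C)C=C | intermediate
8 | {3-ethenyl-4-[(3-methylpenta-1,4-dien-3-yl)oxy]phenyl}lithium | [Li]c1ccc(OC(C)(C=C)C=C)c(C=C)c1 | intermediate
9 | lithium {3-ethenyl-4-[(3-methylpenta-1,4-dien-3-yl)oxy]phenyl}triisopropoxyborate | [Li+].CC(C)O[B-](OC(C)C)(OC(C)C)c1ccc(OC(C)(C=C)C=C)c(C=C)c1 | intermediate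
10 | 3-ethenyl-4-[(3-methylpenta-1,4-dien-3-yl)oxy]phenol | C=Cc1cc(O)ccc1OC(C)(C=C)C=C | intermediate
11 | tert-butyl{3-ethenyl-4-[(3-methylpenta-1,4-dien-3-yl)oxy]phenoxy}dimethylsilane (achiral) | C=Cc1cc(O[Si](C)(C)C(C)(C)C)ccc1OC(C)(C=C)C=C | intermediate
12 | (S)-tert-butyl[(2-ethenyl-2-methyl-2H-chromen-6-yl)oxy]dimethylsilane | C=C[C@@]1(C)C=Cc2cc(O[Si](C)(C)C(C)(C)C)ccc2O1 | intermediate
13 | dihydro-β-ionone, 4-(2,6,6-trimethylcyclohex-1-en-1-yl)butan-2-one | CC(=O)CCC1=C(C)CCCC1(C)C | starting material
14 | diethyl 4-(2,6,6-trimethylcyclohex-1-en-1-yl)but-1-en-2-yl phosphate | C=C(CCC1=C(C)CCCC1(C)C)OP(=O)(OCC)OCC | intermediate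
15 | 2-(but-3-yn-1-yl)-1,3,3-trimethylcyclohex-1-ene | C#CCCC1=C(C)CCCC1(C)C | intermediate
16 | dimethyl[(E)-2-methyl-4-(2,6,6-trimethylcyclohex-1-en-1-yl)but-1-en-1-yl]alane | C/C(CCC1=C(C)CCCC1(C)C)=C\[Al](C)C | intermediate
17 | 2-[(E)-4-iodo-3-methylbut-3-en-1-yl]-1,3,3-trimethylcyclohex-1-ene | C/C(CCC1=C(C)CCCC1(C)C)=C\I | intermediate
18 | 9-{2-[(S)-6-(tert-butyldimethylsilyloxy)-2-methyl-2H-chromen-2-yl]ethyl}-9-borabicyclo[3.3.1]nonane | C1CC2CCCC(C1)B2CC[C@@]1(C)C=Cc2cc(O[Si](C)(C)C(C)(C)C)ccc2O1 | intermediate
19 | tert-butyldimethyl({(S)-2-methyl-2-[(E)-4-methyl-6-(2,6,6-trimethylcyclohex-1-en-1-yl)hex-3-en-1-yl]-2H-chromen-6-yl}oxy)silane | CC1=C(CC/C(C)=C/CC[C@@]2(C)C=Cc3cc(O[Si](C)(C)C(C)(C)C)ccc3O2)C(C)(C)CCC1 | intermediate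
20 | (S)-2-methyl-2-[(E)-4-methyl-6-(2,6,6-trimethylcyclohex-1-en-1-yl)hex-3-en-1-yl]-2H-chromen-6-ol | CC1=C(CC/C(C)=C/CC[C@@]2(C)C=Cc3cc(O)ccc3O2)C(C)(C)CCC1 | target

**Step count and risks**

Total step count: 10. Longest linear sequence: 8 steps (steps 1 to 6, then 9 and 10); steps 7 and 8 make the side-chain fragment.

Steps most likely to fail:

1. Step 6. The catalyst may discriminate the two enantiotopic vinyl groups only partly, or ring closure at the hindered vinyl groups may stall while the styrene homocouples or the catalyst decays. The fallback sets out from 11 and comes back at 12, and replaces asymmetric catalysis by ring closure without enantiocontrol and separation of enantiomers. Compound 11 would be cyclised with RuCl2(=CHPh)(PCy3)(H2IMes) (second-generation Grubbs catalyst; Cy = cyclohexyl, H2IMes = 1,3-dimesitylimidazolidin-2-ylidene) in CH2Cl2 at 30–40 °C to racemic tert-butyl[(2-ethenyl-2-methyl-2H-chromen-6-yl)oxy]dimethylsilane F1. Preparative chromatography on a cellulose tris(3,5-dimethylphenylcarbamate) stationary phase would then give the (S)-enantiomer, which is compound 12, beside (R)-tert-butyl[(2-ethenyl-2-methyl-2H-chromen-6-yl)oxy]dimethylsilane F2, which is set aside.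

2. Step 4. Butyllithium or the aryllithium may add to the styrene double bond and start anionic oligomerisation before the borate captures it, and the labile ether may be lost during the oxidative work-up. The fallback sets out from 7 and comes back at 12; the bromide is carried through the ring closure and exchanged for oxygen on the chromene, which has no terminal styrene. Bromide 7 would be cyclised with the same chiral molybdenum alkylidene (C6H6, 22 °C) to (S)-6-bromo-2-ethenyl-2-methyl-2H-chromene F3. Treatment with n-BuLi in THF at −78 °C would give [(S)-2-ethenyl-2-methyl-2H-chromen-6-yl]lithium F4, which B(OiPr)3 would trap as lithium [(S)-2-ethenyl-2-methyl-2H-chromen-6-yl]triisopropoxyborate F5. Oxidation with aq NaOH and H2O2 at 0 °C would give (S)-2-ethenyl-2-methyl-2H-chromen-6-ol F6, and silylation with TBSCl and imidazole in DMF would give compound 12.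

3. Step 2. The hindered tertiary alkoxide may substitute slowly, so that its reversible addition to the formyl group and hydride-transfer disproportionation of the aldehyde consume the electrophile. The fallback sets out from 3 (through its alkoxide 5) and comes back at 6; a nitrile replaces the formyl group as the activating group and is reduced afterwards. Alkoxide 5 (from 3 with NaH in DMF at 0 °C) would displace fluoride from 5-bromo-2-fluorobenzonitrile at 0 °C to rt to give 5-bromo-2-[(3-methylpenta-1,4-dien-3-yl)oxy]benzonitrile F7. Reduction with i-Bu2AlH (1.1 equiv) in toluene at −78 °C should stop at N-(diisobutylaluminio)-1-{5-bromo-2-[(3-methylpenta-1,4-dien-3-yl)oxy]phenyl}methanimine F8, and hydrolysis with aq potassium sodium tartrate and a pH 5 buffer would release aldehyde 6.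

Further compounds
F1 | step 6 | racemic tert-butyl[(2-ethenyl-2-methyl-2H-chromen-6-yl)oxy]dimethylsilane | C=CC1(C)C=Cc2cc(O[Si](C)(C)C(C)(C)C)ccc2O1
F2 | step 6 | (R)-tert-butyl[(2-ethenyl-2-methyl-2H-chromen-6-yl)oxy]dimethylsilane | C=C[C@]1(C)C=Cc2cc(O[Si](C)(C)C(C)(C)C)ccc2O1
F3 | step 4 | (S)-6-bromo-2-ethenyl-2-methyl-2H-chromene | C=C[C@@]1(C)C=Cc2cc(Br)ccc2O1
F4 | step 4 | [(S)-2-ethenyl-2-methyl-2H-chromen-6-yl]lithium | C=C[C@@]1(C)C=Cc2cc([Li])ccc2O1
F5 | step 4 | lithium [(S)-2-ethenyl-2-methyl-2H-chromen-6-yl]triisopropoxyborate | [Li+].C=C[C@@]1(C)C=Cc2cc([B-](OC(C)C)(OC(C)C)OC(C)C)ccc2O1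
F6 | step 4 | (S)-2-ethenyl-2-methyl-2H-chromen-6-ol | C=C[C@@]1(C)C=Cc2cc(O)ccc2O1
F7 | step 2 | 5-bromo-2-[(3-methylpenta-1,4-dien-3-yl)oxy]benzonitrile | N#Cc1cc(Br)ccc1OC(C)(C=C)C=C
F8 | step 2 | N-(diisobutylaluminio)-1-{5-bromo-2-[(3-methylpenta-1,4-dien-3-yl)oxy]phenyl}methanimine | CC(C)C[Al](CC(C)C)N=Cc1cc(Br)ccc1OC(C)(C=C)C=C
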